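Start at the last readings. Sub turns into Prd with Cat in closed flasks, and the question is how much Prd a smaller charge holds at the same clock time.

the same everywhere: Cat 0.0300 M
- west: Sub 0.600 M
- east: Sub 0.300 M
- north: Sub 0.300 M
- north-east: Sub 0.200 M; time 55 min

| run | time / min | [Prd] / M |
|---|---|---|
| west run | 6.9 | 0.028 |
| west run | 14 | 0.070 |
| west run | 21 | 0.139 |
| west run | 28 | 0.201 |
| west run | 34 | 0.230 |
| west run | 41 | 0.250 |
| west run | 48 | 0.267 |
| west run | 55 | 0.266 |
| east run | 6.9 | 0.006 |
| east run | 14 | 0.016 |
| east run | 21 | 0.048 |
| east run | 28 | 0.047 |
| east run | 34 | 0.059 |
| east run | 41 | 0.075 |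
| east run | 48 | 0.077 |
| east run | 55 | 0.083 |
| north run | 6.9 | 0.012 |
| north run | 14 | 0.030 |
| north run | 21 | 0.041 |
| north run | 28 | 0.060 |
| north run | 34 | 0.063 |
| north run | 41 | 0.073 |
| north run | 48 | 0.077 |
| north run | 55 | 0.075 |

(readings scatter by 0.006 M)

- reaction order in [Sub] at the outset, round the charge of the west run, defined at two percent of the Sub turned into Prd (one fixed amount of Prd, the same in the runs compared)
- Prd in the north-east run at 55 min, as a share of the Sub charged

- Overall: Sub -> Prd, with Cat as catalyst.
- Constant volume, constant temperature.
- An order is taken over about fifteen percent of the charge, up and down.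

The bench rule for a curve that flattens is a fixed share: the same part of any charge ends as Prd. At 55 min the west flask holds 44.3 % of its Sub as Prd, while the east and north repeats, averaged at 0.0790 M, hold 26.3 %. The rule stops there: a charge ratio of 2.00 moves the share by a ratio of 1.68, so the share climbs with the charge.

The last readings can be put as odds instead: Prd made over Sub charged and not made into Prd, whatever has become of that Sub. Those odds divided by the charge are the odds per molar, 1.19 /M for the east and north average and 1.33 /M for the west flask. That gap of 0.140 /M is smaller than the 0.164 /M between the two repeats, so the scatter covers it. Carried to the north-east charge, the value from the nearer charge, 1.19 /M, gives this reckoning a share of 19.2 %.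

The forecast says 1.3 for the order and 20 % for the share: “Plateaus fit second order with a fixed integral”. That integral is this same quantity, which the forecast puts at 1.3 /M, and its share stands above the 19.2 % reckoned here.

The flask gives an order of 1.1 and a share of 20.9 %, and the forecast held within its margins.

    2 Cat ⇌ Cat2, settled at all times (46.20 /M)
    Cat + Sub → Prd + Cat (0.3462 /M/min)
    Sub + Prd → 2 Prd (0.2532 /M/min)
    Sub → X (0.02892 /min)

The north-east flask's odds per molar come to 1.32 /M, against the 1.19 /M carried to it. The main reason for the Prd missing from its charge is the reaction of Sub to X: the north-east flask without that step reaches 62.6 % of its charge as Prd, against 20.9 %. In that run the odds per molar stand higher than 1.32 /M, at 8.36 /M.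

Readings and results come from a simulation from invented constants; the scatter is artificial.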